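The data were computed with made-up constants; noise was put on by code.

The ratio I began with was Q to D: 0.867 in the maple run and 1.30 in eta, beta and alpha. So D outnumbered Q in maple, and Q outnumbered D in the new flasks.

the same everywhere: Z 10 mM; Q 0.26 mol%
- maple: D 30 µM; temperature 35 °C; run made earlier
- eta: D 20 µM; temperature 35 °C; time 1.0 h
- beta: D 20 µM; temperature 5 °C; time 1.0 h
- alpha: D 20 µM; at 5 °C until 12 min, from then on at 35 °C; time 1.0 h

maple run (percent of the Z charged)

| time / min | G / % | Z / % |
|---|---|---|
| 1.00 | 0 | 96 |
| 3.00 | 2 | 97 |
| 6.00 | 12 | 92 |
| 8.00 | 16 | 80 |
| 12.0 | 26 | 70 |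

(standard deviation of a reading: 2 percentage points)

- the earlier runs do not show what temperature does; that part of a forecast is a guess

* which flask leads in amount of G, in percent of the Z charged ("all alike" within 1.5 percentage points) (eta / beta / alpha / all alike)
* how much G is there at the end, in percent of the Z charged: eta
* how much G is there at the end, in percent of the Z charged: beta
* how much G is there at the end, in percent of the Z charged: alpha

I kept a ledger for Q, supposing that each Q either meets a D and is lost or starts a chain that goes on making G. Each new flask was charged with 26.0 µM of Q and 20 µM of D. If every D claims one Q, the first entry is 20 µM lost, and the balance is 6.00 µM. I called this balance the spare Q, the charge of Q less the charge of D.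

The same entry for maple came to −4.00 µM, so maple had no spare Q, and yet its G was read at 26 % after 12.0 min. Some Q must therefore have got past D, so I took the spare Q as a low estimate of the chains, not as their count.

From the maple readings at 6.00 min and 12.0 min I read a pseudo-first-order constant of 0.0289 min⁻¹. Eta had less D than maple and the same Q, so I carried that constant over to eta as a cautious estimate. Allowing a lag of 3.00 min, I expected about 80.7 % G in eta. For beta and alpha the ratio is the same, but the earlier runs do not show what temperature does, so I committed to no figure for them. Guessing that cold slows the flask, I expected eta to lead alpha, which spent its first 12 min cold, and beta, which stayed cold.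

The forecast put eta in the lead, with 84 % for eta, 10 % for beta and 78 % for alpha. Its ground for the later rate was this: “I also assume D doesn't change the later rate”.

The flasks put eta in the lead, with 94.6 % G in eta, 21.1 % in beta and 90.6 % in alpha.

    Z + Q → J + G (k = 9.10 L mol⁻¹ min⁻¹, Ea = 44.0 kJ mol⁻¹)
    Z + J → G + J, rate k2*[J]*[Z] (k = 6600 L mol⁻¹ min⁻¹, Ea = 49.0 kJ mol⁻¹)
    Q + D → L (k = 21000 L mol⁻¹ min⁻¹, Ea = 43.0 kJ mol⁻¹)
    (constants at 35 °C)

In eta at 1.00 h, J, the living end, stood at 8.03 µM, above the spare Q of 6.00 µM. L stood at 17.9 µM, and with the Q remaining the entries summed to 26.0 µM. A neighbouring flask, beta with 4.0 mM of Z at the same loading, was charged with 10.4 µM of Q, so its spare Q was −9.60 µM. At 1.00 h it held 0.977 µM of J, 8.93 µM of L and 4.7 % of its Q, and its G stood at 3.54 %.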